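**Plan**
- The retrosynthesis first cuts the furan O–C2 bond together with the protecting groups, then the pyranone O1–C8a bond (enolate oxygen onto an aryl fluoride), then the C3–C4 bond between a ring-A aldehyde (12) and a ring-B arylacetate (22).
- Aldehyde 12 goes back to chromene 8 by two ortho-lithiations, 8 to chromanol 6, and 6 to the symmetrical 2,6-difluoro-4-(methoxymethoxy)benzaldehyde 2 plus the C–C–O unit of 2,2-dimethyloxirane 3.
- Enabling feature: in ring A the oxygen-bearing carbons C5, C7, C8a alternate with the carbon-bearing C4a, C6, C8. The pyran oxygen (on C7) and the pyranone oxygen (on C8a) both flank C8, so C8 enters as a formyl carbon between two equivalent fluorines. One fluorine leaves when the pyran ring closes, the other when the pyranone closes.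
- Forward order: dimethylpyran ring (steps 2–3), ring-A substituents (4), ring-B arylacetate (5–8), union (9–10), pyranone ring (11), furan ring with deprotection (12–13).
- Stereochemistry: the target has no stereocenter; those of 5–7, 10, 11, 24, 25 are transient, uncontrolled and erased in steps 3, 4, 10 and 11.

Key step: step 2

Remark: target positions follow coumaronochromone usage (ring A: C4a, C5–C8, C8a; pyranone: O1, C2–C4; ring B: C1'–C6'); intermediates are numbered as chromenes or benzenes. Starting materials 1, 3 and 13 are taken as purchasable.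

**Step 1**
Reactants: 1 2,6-difluoro-4-hydroxybenzaldehyde
Product: 2 2,6-difluoro-4-(methoxymethoxy)benzaldehyde
Conditions: MOMCl, i-Pr2NEt, CH2Cl2, 0 °C → rt
Reagents that add atoms: chloromethyl methyl ether (MOMCl), COCCl
Why: O-alkylation of the acidic phenol (Williamson-type acetal formation) should be clean because the phenoxide is the only nucleophile, and the MOM ether later serves as ortho-directing group and is removable with mild acid.

**Step 2**
Reactants: 2 2,6-difluoro-4-(methoxymethoxy)benzaldehyde; 3 2,2-dimethyloxirane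
Product: 6 rac-5-fluoro-7-(methoxymethoxy)-2,2-dimethyl-3,4-dihydro-2H-chromen-4-ol, via β-lithioalkoxide 4 (not isolated), via dilithium diolate 5 (not isolated)
Conditions: LiDBB (from Li and 4,4'-di-tert-butylbiphenyl), 3, THF, −78 °C; then 2, −78 °C; then DMPU, 65 °C; H2O
Reagents that add atoms: none
Why: Proposed new method: reductive opening of the epoxide at its CH2–O bond should give the β-lithioalkoxide 4, a 1,3-C,O-dinucleophile, whose primary C–Li adds to the aldehyde of 2 at −78 °C to give diolate 5; on warming with DMPU the tertiary alkoxide of 5 should displace an ortho fluoride by addition–elimination (SNAr), so that the C3–C4 bond and the aryl C–O bond of the pyran ring arise in one flask. The closest known reaction types are the addition of epoxide-derived β-lithioalkoxides to aldehydes (1,3-diol synthesis) and the base-mediated SNAr cyclisation of 3-(2-fluoroaryl)propanols to chromans. The ring closes in a 6-exo-trig sense at the fluorine-bearing ring carbon, helped by the gem-dimethyl group and by the inductive pull of the second fluorine and the meta acetal oxygen. The one new stereocenter (C4 carbinol) forms without control as a racemate and is removed in step 3. Carbonyl addition must precede any attack on C–F or ring lithiation, which the low temperature secures; regioselectivity of the ring closure is not an issue because the two fluorines of 2 are equivalent by symmetry, and the fluorine that remains is the leaving group needed for the pyranone closure in step 11.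

**Step 3**
Reactants: 6 rac-5-fluoro-7-(methoxymethoxy)-2,2-dimethyl-3,4-dihydro-2H-chromen-4-ol
Product: 8 5-fluoro-7-(methoxymethoxy)-2,2-dimethyl-2H-chromene, via benzylic mesylate 7 (not isolated)
Conditions: MsCl, Et3N, CH2Cl2, 0 → 40 °C
Reagents that add atoms: none
Why: Mesylation of the benzylic alcohol gives 7, which should ionise readily (cation stabilised by the ring oxygen and the para acetal oxygen) and lose a C3 proton to Et3N, the standard chroman-4-ol to 2H-chromene dehydration (E1 elimination), which also erases the stereocenter.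

**Step 4**
Reactants: 8 5-fluoro-7-(methoxymethoxy)-2,2-dimethyl-2H-chromene
Product: 12 5-fluoro-7-(methoxymethoxy)-2,2-dimethyl-8-(3-methylbut-2-en-1-yl)-2H-chromene-6-carbaldehyde, via C6 aryllithium 9 (not isolated), via lithium hemiaminal 10 (not isolated), via C8-lithiated hemiaminal 11 (not isolated)
Conditions: s-BuLi, THF, −78 °C; DMF (1.0 equiv), −78 °C; s-BuLi, TMEDA, −78 → −40 °C; CuBr·SMe2 (10 mol%), prenyl bromide, −78 → 0 °C; H2O
Reagents that add atoms: N,N-dimethylformamide, CN(C)C=O; 1-bromo-3-methylbut-2-ene (prenyl bromide), CC(C)=CCBr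
Why: Directed ortho-metalation should remove C6–H, the most acidic ring proton (between F and OMOM), DMF converts aryllithium 9 into lithium hemiaminal 10, which masks the aldehyde in the flask (α-amino alkoxide protection) so that the second deprotonation can only take the last ring proton C8–H (between OMOM and the pyran oxygen) to give 11, and copper-catalysed SN2 allylation with prenyl bromide followed by hydrolysis should deliver 12.

**Step 5**
Reactants: 13 1,3-bis(methoxymethoxy)benzene
Product: 15 1,3-bis(methoxymethoxy)-2-(3-methylbut-2-en-1-yl)benzene, via C2 aryllithium 14 (not isolated)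
Conditions: n-BuLi, THF, 0 °C; CuBr·SMe2 (10 mol%), prenyl bromide, −78 °C → rt
Reagents that add atoms: 1-bromo-3-methylbut-2-ene (prenyl bromide), CC(C)=CCBr
Why: Directed ortho-metalation at the doubly activated C2–H between the two MOM ethers and copper-catalysed allylation of aryllithium 14 is a standard way to place a prenyl group between two phenolic oxygens.

**Step 6**
Reactants: 15 1,3-bis(methoxymethoxy)-2-(3-methylbut-2-en-1-yl)benzene
Product: 18 2,4-bis(methoxymethoxy)-3-(3-methylbut-2-en-1-yl)phenol, via C4 aryllithium 16 (not isolated), via aryl dimethyl boronate 17 (not isolated)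
Conditions: n-BuLi, TMEDA, THF, −78 → 0 °C; B(OMe)3, −78 °C → rt; H2O2, aq NaOH, 0 °C
Reagents that add atoms: hydrogen peroxide, OO
Why: A second ortho-lithiation next to a MOM ether (the two candidate positions are equivalent by symmetry) gives 16, borylation gives 17, and alkaline peroxide oxidation (1,2-aryl shift from boron to oxygen) should give the phenol without touching the prenyl alkene.

**Step 7**
Reactants: 18 2,4-bis(methoxymethoxy)-3-(3-methylbut-2-en-1-yl)phenol
Product: 19 [2,4-bis(methoxymethoxy)-3-(3-methylbut-2-en-1-yl)phenoxy]tri(propan-2-yl)silane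
Conditions: TIPSCl, imidazole, DMF, rt
Reagents that add atoms: chlorotri(propan-2-yl)silane (TIPSCl), CC(C)[Si](Cl)(C(C)C)C(C)C
Why: Standard silyl ether formation protects the phenol with a bulky, non-coordinating group that shields the neighbouring ring position from lithiation in step 8.

**Step 8**
Reactants: 19 [2,4-bis(methoxymethoxy)-3-(3-methylbut-2-en-1-yl)phenoxy]tri(propan-2-yl)silane
Product: 22 methyl 2-{2,4-bis(methoxymethoxy)-3-(3-methylbut-2-en-1-yl)-5-[tri(propan-2-yl)silyloxy]phenyl}acetate, via aryllithium 20 (not isolated), via arylzinc chloride 21 (not isolated)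
Conditions: s-BuLi, TMEDA, THF, −78 °C; ZnCl2, −78 °C → rt; methyl bromoacetate, Ni(acac)2 (5 mol%), PPh3 (10 mol%), rt
Reagents that add atoms: methyl bromoacetate, COC(=O)CBr
Why: Directed ortho-metalation should take the only ring proton next to a MOM ether (the other is shielded by the silyl ether), transmetalation gives arylzinc 21, and nickel-catalysed Negishi-type coupling with methyl bromoacetate is a known route to arylacetic esters.

**Step 9**
Reactants: 12 5-fluoro-7-(methoxymethoxy)-2,2-dimethyl-8-(3-methylbut-2-en-1-yl)-2H-chromene-6-carbaldehyde; 22 methyl 2-{2,4-bis(methoxymethoxy)-3-(3-methylbut-2-en-1-yl)-5-[tri(propan-2-yl)silyloxy]phenyl}acetate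
Product: 24 methyl 2-{2,4-bis(methoxymethoxy)-3-(3-methylbut-2-en-1-yl)-5-[tri(propan-2-yl)silyloxy]phenyl}-3-[5-fluoro-7-(methoxymethoxy)-2,2-dimethyl-8-(3-methylbut-2-en-1-yl)-2H-chromen-6-yl]-3-hydroxypropanoate (mixture of racemic diastereomers), via lithium ester enolate 23 (not isolated)
Conditions: 22, LiN(SiMe3)2, THF, −78 °C; 12, −78 °C; AcOH, −78 °C
Reagents that add atoms: none
Why: Aldol addition of lithium enolate 23 to the hindered but highly electrophilic aldehyde at −78 °C with a cold quench (to avoid retro-aldol) should form the C3–C4 bond; the two new stereocenters form without control and are erased in steps 10 and 11.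

**Step 10**
Reactants: 24 the β-hydroxy ester of step 9
Product: 25 methyl 2-{2,4-bis(methoxymethoxy)-3-(3-methylbut-2-en-1-yl)-5-[tri(propan-2-yl)silyloxy]phenyl}-3-[5-fluoro-7-(methoxymethoxy)-2,2-dimethyl-8-(3-methylbut-2-en-1-yl)-2H-chromen-6-yl]-3-oxopropanoate (racemic, enolisable)
Conditions: Dess–Martin periodinane, CH2Cl2, 0 °C → rt
Reagents that add atoms: none
Why: Dess–Martin oxidation of the benzylic secondary alcohol to the ketone should tolerate the alkenes, acetals and silyl ether and gives the β-keto ester, whose remaining stereocenter is enolisable and racemic.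

**Step 11**
Reactants: 25 the β-keto ester of step 10
Product: 26 3-{2,4-bis(methoxymethoxy)-3-(3-methylbut-2-en-1-yl)-5-[tri(propan-2-yl)silyloxy]phenyl}-2-methoxy-5-(methoxymethoxy)-8,8-dimethyl-6-(3-methylbut-2-en-1-yl)-4H,8H-pyrano[2,3-f]chromen-4-one
Conditions: NaH, THF, 65 °C
Reagents that add atoms: none
Why: The sodium enolate of the β-keto ester should close the 4-pyranone by intramolecular SNAr (addition–elimination) of its ester-derived oxygen at the only remaining C–F carbon, which is ortho to the aroyl carbonyl, the known route from 2-fluoroaroyl acetates to 2-alkoxychromones; the stereocenter becomes sp2.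

**Step 12**
Reactants: 26 the silyl-protected 2-methoxy pyranochromenone of step 11
Product: 27 3-[5-hydroxy-2,4-bis(methoxymethoxy)-3-(3-methylbut-2-en-1-yl)phenyl]-2-methoxy-5-(methoxymethoxy)-8,8-dimethyl-6-(3-methylbut-2-en-1-yl)-4H,8H-pyrano[2,3-f]chromen-4-one
Conditions: Bu4NF, AcOH, THF, 0 °C
Reagents that add atoms: none
Why: Fluoride cleaves the aryl silyl ether (desilylation driven by Si–F bond formation) under acetic acid buffering, which should leave the 2-methoxypyranone and the MOM ethers intact.

**Step 13**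
Reactants: 27 the phenol of step 12
Product: 29 target CNP0329721.0, via tetrahydroxy 2-methoxyisoflavone 28 (not isolated)
Conditions: HCl (1.25 M in MeOH), THF, 0 → 40 °C
Reagents that add atoms: none
Why: Acid-catalysed acetal exchange with methanol should remove the three MOM groups as dimethoxymethane, and the freed 2'-hydroxyl of 28 then adds to C2 of the O-protonated 2-methoxy-4-pyranone (pyrylium form, 5-exo attack on the C2=O+ bond) and expels methanol (addition–elimination), closing the furan ring; anhydrous conditions prevent hydrolysis of C2–OMe to a 4-hydroxycoumarin.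

**Compound list**
1 | 2,6-difluoro-4-hydroxybenzaldehyde | O=Cc1c(F)cc(O)cc1F | starting material
2 | 2,6-difluoro-4-(methoxymethoxy)benzaldehyde | COCOc1cc(F)c(C=O)c(F)c1 | intermediate
3 | 2,2-dimethyloxirane | CC1(C)CO1 | starting material
4 | lithium 1-lithio-2-methylpropan-2-olate | [Li]CC(C)(C)O[Li] | intermediate (not isolated)
5 | dilithium 1-[2,6-difluoro-4-(methoxymethoxy)phenyl]-3-methylbutane-1,3-diolate (racemic) | COCOc1cc(F)c(C(O[Li])CC(C)(C)O[Li])c(F)c1 | intermediate (not isolated)
6 | rac-5-fluoro-7-(methoxymethoxy)-2,2-dimethyl-3,4-dihydro-2H-chromen-4-ol | COCOc1cc(F)c2C(O)CC(C)(C)Oc2c1 | intermediate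
7 | rac-5-fluoro-7-(methoxymethoxy)-2,2-dimethyl-3,4-dihydro-2H-chromen-4-yl methanesulfonate | COCOc1cc(F)c2C(OS(C)(=O)=O)CC(C)(C)Oc2c1 | intermediate (not isolated)
8 | 5-fluoro-7-(methoxymethoxy)-2,2-dimethyl-2H-chromene | COCOc1cc(F)c2C=CC(C)(C)Oc2c1 | intermediate
9 | [5-fluoro-7-(methoxymethoxy)-2,2-dimethyl-2H-chromen-6-yl]lithium | COCOc1cc2OC(C)(C)C=Cc2c(F)c1[Li] | intermediate (not isolated)
10 | lithium (dimethylamino)[5-fluoro-7-(methoxymethoxy)-2,2-dimethyl-2H-chromen-6-yl]methanolate (racemic) | COCOc1cc2OC(C)(C)C=Cc2c(F)c1C(O[Li])N(C)C | intermediate (not isolated)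
11 | lithium (dimethylamino)[5-fluoro-8-lithio-7-(methoxymethoxy)-2,2-dimethyl-2H-chromen-6-yl]methanolate (racemic) | COCOc1c([Li])c2OC(C)(C)C=Cc2c(F)c1C(O[Li])N(C)C | intermediate (not isolated)
12 | 5-fluoro-7-(methoxymethoxy)-2,2-dimethyl-8-(3-methylbut-2-en-1-yl)-2H-chromene-6-carbaldehyde | COCOc1c(CC=C(C)C)c2OC(C)(C)C=Cc2c(F)c1C=O | intermediate
13 | 1,3-bis(methoxymethoxy)benzene | COCOc1cccc(OCOC)c1 | starting material
14 | [2,6-bis(methoxymethoxy)phenyl]lithium | COCOc1cccc(OCOC)c1[Li] | intermediate (not isolated)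
15 | 1,3-bis(methoxymethoxy)-2-(3-methylbut-2-en-1-yl)benzene | COCOc1cccc(OCOC)c1CC=C(C)C | intermediate
16 | [2,4-bis(methoxymethoxy)-3-(3-methylbut-2-en-1-yl)phenyl]lithium | COCOc1ccc([Li])c(OCOC)c1CC=C(C)C | intermediate (not isolated)
17 | dimethyl [2,4-bis(methoxymethoxy)-3-(3-methylbut-2-en-1-yl)phenyl]boronate | COCOc1ccc(B(OC)OC)c(OCOC)c1CC=C(C)C | intermediate (not isolated)
18 | 2,4-bis(methoxymethoxy)-3-(3-methylbut-2-en-1-yl)phenol | COCOc1ccc(O)c(OCOC)c1CC=C(C)C | intermediate
19 | [2,4-bis(methoxymethoxy)-3-(3-methylbut-2-en-1-yl)phenoxy]tri(propan-2-yl)silane | COCOc1ccc(O[Si](C(C)C)(C(C)C)C(C)C)c(OCOC)c1CC=C(C)C | intermediate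
20 | {2,4-bis(methoxymethoxy)-3-(3-methylbut-2-en-1-yl)-5-[tri(propan-2-yl)silyloxy]phenyl}lithium | COCOc1c([Li])cc(O[Si](C(C)C)(C(C)C)C(C)C)c(OCOC)c1CC=C(C)C | intermediate (not isolated)
21 | chloro{2,4-bis(methoxymethoxy)-3-(3-methylbut-2-en-1-yl)-5-[tri(propan-2-yl)silyloxy]phenyl}zinc | COCOc1c([Zn]Cl)cc(O[Si](C(C)C)(C(C)C)C(C)C)c(OCOC)c1CC=C(C)C | intermediate (not isolated)
22 | methyl 2-{2,4-bis(methoxymethoxy)-3-(3-methylbut-2-en-1-yl)-5-[tri(propan-2-yl)silyloxy]phenyl}acetate | COCOc1c(CC(=O)OC)cc(O[Si](C(C)C)(C(C)C)C(C)C)c(OCOC)c1CC=C(C)C | intermediate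
23 | lithium enolate of 22 (enolate geometry not defined) | COCOc1c(C=C(O[Li])OC)cc(O[Si](C(C)C)(C(C)C)C(C)C)c(OCOC)c1CC=C(C)C | intermediate (not isolated)
24 | β-hydroxy ester from 12 and 22 (mixture of racemic diastereomers) | COCOc1c(CC=C(C)C)c2OC(C)(C)C=Cc2c(F)c1C(O)C(C(=O)OC)c1cc(O[Si](C(C)C)(C(C)C)C(C)C)c(OCOC)c(CC=C(C)C)c1OCOC | intermediate
25 | β-keto ester (racemic, enolisable) | COCOc1c(CC=C(C)C)c2OC(C)(C)C=Cc2c(F)c1C(=O)C(C(=O)OC)c1cc(O[Si](C(C)C)(C(C)C)C(C)C)c(OCOC)c(CC=C(C)C)c1OCOC | intermediate
26 | 3-{2,4-bis(methoxymethoxy)-3-prenyl-5-[tri(propan-2-yl)silyloxy]phenyl}-2-methoxy-5-(methoxymethoxy)-8,8-dimethyl-6-prenyl-4H,8H-pyrano[2,3-f]chromen-4-one | COCOc1c(CC=C(C)C)c2OC(C)(C)C=Cc2c2oc(OC)c(-c3cc(O[Si](C(C)C)(C(C)C)C(C)C)c(OCOC)c(CC=C(C)C)c3OCOC)c(=O)c12 | intermediate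
27 | 3-[5-hydroxy-2,4-bis(methoxymethoxy)-3-prenylphenyl]-2-methoxy-5-(methoxymethoxy)-8,8-dimethyl-6-prenyl-4H,8H-pyrano[2,3-f]chromen-4-one | COCOc1c(CC=C(C)C)c2OC(C)(C)C=Cc2c2oc(OC)c(-c3cc(O)c(OCOC)c(CC=C(C)C)c3OCOC)c(=O)c12 | intermediate
28 | 5-hydroxy-2-methoxy-8,8-dimethyl-6-prenyl-3-(2,4,5-trihydroxy-3-prenylphenyl)-4H,8H-pyrano[2,3-f]chromen-4-one | Oc1c(CC=C(C)C)c2OC(C)(C)C=Cc2c2oc(OC)c(-c3cc(O)c(O)c(CC=C(C)C)c3O)c(=O)c12 | intermediate (not isolated)
29 | CNP0329721.0: coumaronochromone (benzofuran fused through its C2–C3 bond to a 4-pyranone) with 5-OH and 6-prenyl on ring A, a 2,2-dimethyl-2H-pyran fused at C7 (oxygen) and C8, and 3'-prenyl plus 4',5'-dihydroxy on ring B; no stereocenter | CC(C)=CCc1c2c(c3oc4oc5c(CC=C(C)C)c(O)c(O)cc5c4c(=O)c3c1O)C=CC(C)(C)O2 | target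

**Step count and risks**
Total steps: 13. Longest linear sequence: 9 (steps 1–4 and 9–13); ring B is a four-step branch (steps 5–8).

Steps most likely to fail:

1. Step 2. The β-lithioalkoxide may undergo β-elimination before it meets the aldehyde, the epoxide radical anion may open at the other C–O bond, or the ring closure may stall because a lithium alkoxide attacks a fluoroarene that carries no acceptor group. The fallback uses known reactions only, sets out from 2 and returns at 6. 2-Methylallylmagnesium chloride (THF, −78 °C) would add to 2 to give rac-1-[2,6-difluoro-4-(methoxymethoxy)phenyl]-3-methylbut-3-en-1-ol F1. Mukaiyama hydration of its 1,1-disubstituted alkene (Co(acac)2, PhSiH3, O2, i-PrOH) would give rac-1-[2,6-difluoro-4-(methoxymethoxy)phenyl]-3-methylbutane-1,3-diol F2. NaH in DMF at 80 °C would then close the tertiary alkoxide onto a ring fluoride to give 6.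

2. Step 4. The first deprotonation may lose regiocontrol, the lithium hemiaminal may break down during the second deprotonation so that s-BuLi adds to the freed aldehyde, or the allylation may go with allylic transposition. The fallback sets out from 8 and returns at 12. The sequence is stopped after DMF and aqueous work-up to isolate 5-fluoro-7-(methoxymethoxy)-2,2-dimethyl-2H-chromene-6-carbaldehyde F3. Condensation with N,N'-dimethylethane-1,2-diamine (toluene, MgSO4) gives the isolable aminal 2-[5-fluoro-7-(methoxymethoxy)-2,2-dimethyl-2H-chromen-6-yl]-1,3-dimethylimidazolidine F4. Lithiation at C8 (s-BuLi, TMEDA, −78 °C) and prenylation give the aminal 2-[5-fluoro-7-(methoxymethoxy)-2,2-dimethyl-8-(3-methylbut-2-en-1-yl)-2H-chromen-6-yl]-1,3-dimethylimidazolidine F5, which wet silica or aqueous oxalic acid hydrolyses to 12.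

3. Step 8. Lithiation may be incomplete or misdirected towards the silyl ether (with silyl migration), the arylzinc may homocouple, or the nickel catalyst may reduce the bromoacetate. The fallback reverses the polarity of the coupling, sets out from 19 and returns at 22. The same ortho-lithiation is quenched with I2 to give the aryl iodide {5-iodo-2,4-bis(methoxymethoxy)-3-(3-methylbut-2-en-1-yl)phenoxy}tri(propan-2-yl)silane F6. Palladium-catalysed α-arylation with the Reformatsky reagent BrZnCH2CO2Me (Pd(dba)2, P(t-Bu)3, THF) would then give 22.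

**Further compounds**
F1 | step 2 | rac-1-[2,6-difluoro-4-(methoxymethoxy)phenyl]-3-methylbut-3-en-1-ol | COCOc1cc(F)c(C(O)CC(C)=C)c(F)c1
F2 | step 2 | rac-1-[2,6-difluoro-4-(methoxymethoxy)phenyl]-3-methylbutane-1,3-diol | COCOc1cc(F)c(C(O)CC(C)(C)O)c(F)c1
F3 | step 4 | 5-fluoro-7-(methoxymethoxy)-2,2-dimethyl-2H-chromene-6-carbaldehyde | COCOc1cc2OC(C)(C)C=Cc2c(F)c1C=O
F4 | step 4 | 2-[5-fluoro-7-(methoxymethoxy)-2,2-dimethyl-2H-chromen-6-yl]-1,3-dimethylimidazolidine | COCOc1cc2OC(C)(C)C=Cc2c(F)c1C1N(C)CCN1C
F5 | step 4 | 2-[5-fluoro-7-(methoxymethoxy)-2,2-dimethyl-8-(3-methylbut-2-en-1-yl)-2H-chromen-6-yl]-1,3-dimethylimidazolidine | COCOc1c(CC=C(C)C)c2OC(C)(C)C=Cc2c(F)c1C1N(C)CCN1C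
F6 | step 8 | {5-iodo-2,4-bis(methoxymethoxy)-3-(3-methylbut-2-en-1-yl)phenoxy}tri(propan-2-yl)silane | COCOc1c(I)cc(O[Si](C(C)C)(C(C)C)C(C)C)c(OCOC)c1CC=C(C)C
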